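**Plan**

1. Retrosynthesis: after the acetonide and a carboxyl group on ring D are put back, ring D is opened to a cyclopentanone by breaking the bond between one C/D fusion carbon and its ring-D neighbour (reverse Wolff contraction). Then follow the two ring-C bonds that join rings B and D (enone–cyclobutene [2+2]), the ring-B C=C (Ramberg–Bäcklund), the chain C1'–C2' bond (Wittig) and the two bonds of a bicyclo[2.2.2]octene (Diels–Alder).
2. Enabling feature: ring D is a cyclobutane cis-fused to ring C whose two non-fusion atoms are plain CH2 groups. It can therefore be cut down from a five-membered ketone fused at the same two carbons, the extruded carbonyl carbon leaving later as CO2.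
3. Forward order: ring A (masked as the bicyclooctene), then the C8 chain carrying the glycerol acetonide, ring B as a cyclobutene, ring C together with a cyclopentanone, ring D by contraction, then decarboxylation and deprotection.
4. Stereochemistry: one catalytic asymmetric endo Diels–Alder reaction fixes the three ring-A centres (all-cis after ozonolysis) and the absolute configuration. The four ladder centres come from enone addition to the convex face of the ring-B cyclobutene, and the Wolff shift keeps the configuration of the migrating fusion carbon.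

Key step: step 16

Remark on the chemistry: rings are lettered A (cyclohexane), B, C, D (cyclobutanes, outward from A); the remote chain makes the two cyclobutene carbons inequivalent, so the photoadduct and everything derived from it up to the decarboxylation, like the α-chloro sulfide and sulfone, are expected as constitutional (and Cl-epimeric) mixtures that all converge, and one isomer is drawn.
Remark on the chemistry: 2,2-dimethyl-1,3-dioxan-5-ol is taken as a purchasable building block.

**Route**

Step 1
Reactants: 1 cyclohexa-1,3-diene; 2 3-acryloyl-1,3-oxazolidin-2-one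
Product: 3 3-[(1S,2S,4S)-bicyclo[2.2.2]oct-5-ene-2-carbonyl]-1,3-oxazolidin-2-one (endo adduct)
Conditions: [Cu((S,S)-t-Bu-box)](SbF6)2 (10 mol %, divalent copper; t-Bu-box = 2,2'-(propane-2,2-diyl)bis[(4S)-4-tert-butyl-4,5-dihydro-1,3-oxazole]), 1 (5 equiv), CH2Cl2, 25 °C
Reagents that add atoms: none
Why: Catalytic asymmetric Diels–Alder reaction in which chelation of the acrylimide to the square-planar divalent copper bis(oxazoline) cation exposes one face of the s-cis dienophile, so the endo addition should set C1, C2 and C4 together in the (2S) sense known for cyclopentadiene with this catalyst (the (R,R) ligand would be used if the opposite sense were observed).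

Step 2
Reactants: 3 endo imide
Product: 4 (1S,2S,4S)-bicyclo[2.2.2]oct-5-ene-2-carboxylic acid
Conditions: LiOH, 30% H2O2, THF/H2O, 0 °C; Na2SO3; then 1 M HCl
Reagents that add atoms: hydrogen peroxide, OO
Why: Hydroperoxide-mediated cleavage of the N-acyl oxazolidinone attacks the exocyclic carbonyl selectively and should leave the α-centre and the alkene untouched.

Step 3
Reactants: 4 bicyclic acid
Product: 6 (3aR,6S,7aS)-6-(hydroxymethyl)hexahydro-2-benzofuran-1(3H)-one, via dihydroxy acid 5 (not isolated)
Conditions: O3, CH2Cl2/MeOH, −78 °C; NaBH4, −78 °C → rt; 2 M HCl to pH 2, rt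
Reagents that add atoms: ozone, [O-][O+]=O
Why: Ozonolysis with borohydride work-up cuts the C5=C6 bridge to an all-cis 1,2,4-trisubstituted cyclohexane, and only the hydroxymethyl group next to the carboxyl can close a cis-fused γ-lactone on acidification, which tells the two new carbinols apart without a protecting group.

Step 4
Reactants: 6 hydroxy lactone
Product: 7 (3aR,6S,7aS)-1-oxooctahydro-2-benzofuran-6-carbaldehyde (numbered as 6)
Conditions: Dess–Martin periodinane, NaHCO3, CH2Cl2, 0 °C → rt
Reagents that add atoms: none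
Why: Dess–Martin oxidation of the primary alcohol under buffered neutral conditions, which should spare the lactone and the epimerisable α-carbon.

Step 5
Reactants: 8 1,7-dibromoheptane; 9 2,2-dimethyl-1,3-dioxan-5-ol
Product: 10 5-[(7-bromoheptyl)oxy]-2,2-dimethyl-1,3-dioxane
Conditions: 9, NaH, DMF, 0 °C; then 8 (4 equiv), Bu4NI (cat.), 0 °C → rt
Reagents that add atoms: none
Why: Williamson ether synthesis (SN2 of the secondary alkoxide on a primary bromide), with the dibromide in excess to hold back double substitution.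

Step 6
Reactants: 10 bromo ether
Product: 11 {7-[(2,2-dimethyl-1,3-dioxan-5-yl)oxy]heptyl}triphenylphosphonium bromide
Conditions: PPh3, NaHCO3 (trace), MeCN, reflux
Reagents that add atoms: triphenylphosphine, c1ccc(cc1)P(c1ccccc1)c1ccccc1
Why: SN2 quaternisation of triphenylphosphine by the primary bromide under neutral conditions that the acetonide tolerates.

Step 7
Reactants: 7 lactone aldehyde; 11 phosphonium bromide
Product: 13 (3aR,6S,7aS)-6-{(1Z)-8-[(2,2-dimethyl-1,3-dioxan-5-yl)oxy]oct-1-en-1-yl}hexahydro-2-benzofuran-1(3H)-one, via phosphorus ylide 12 (not isolated)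
Conditions: 11, NaN(SiMe3)2, THF, −78 → 0 °C; then 7, −78 °C → rt
Reagents that add atoms: none
Why: Wittig olefination with a non-stabilised ylide, which should add to the aldehyde at −78 °C much faster than it enolises it or attacks the lactone; the expected (Z) geometry is irrelevant because the alkene is hydrogenated next.

Step 8
Reactants: 13 alkenyl lactone
Product: 14 (3aR,6S,7aS)-6-{8-[(2,2-dimethyl-1,3-dioxan-5-yl)oxy]octyl}hexahydro-2-benzofuran-1(3H)-one
Conditions: H2 (1 atm), Pd/C (10% palladium on carbon), EtOAc, rt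
Reagents that add atoms: none
Why: Heterogeneous catalytic hydrogenation of the disubstituted alkene under neutral conditions; no stereocentre is involved.

Step 9
Reactants: 14 saturated lactone
Product: 15 [(1R,2S,4S)-4-{8-[(2,2-dimethyl-1,3-dioxan-5-yl)oxy]octyl}cyclohexane-1,2-diyl]dimethanol (all-cis)
Conditions: LiAlH4, THF, 0 °C → rt; H2O/NaOH work-up
Reagents that add atoms: none
Why: Hydride reduction of the lactone gives the cis-1,2-bis(hydroxymethyl) diol, while the acetal and the ether are inert.

Step 10
Reactants: 15 diol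
Product: 16 bis(methanesulfonate) of 15
Conditions: MsCl, Et3N, CH2Cl2, 0 °C
Reagents that add atoms: methanesulfonyl chloride, CS(=O)(=O)Cl
Why: Sulfonylation of both primary alcohols turns them into leaving groups without touching a stereocentre.

Step 11
Reactants: 16 dimesylate
Product: 17 (3aS,5S,7aR)-5-{8-[(2,2-dimethyl-1,3-dioxan-5-yl)oxy]octyl}octahydro-2-benzothiophene
Conditions: Na2S·9H2O, DMF, 60 °C
Reagents that add atoms: sodium sulfide, [Na+].[Na+].[S-2]
Why: Double SN2 displacement by sulfide closes the cis-fused thiolane, the usual entry to Ramberg–Bäcklund substrates.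

Step 12
Reactants: 17 thiolane
Product: 19 α-chloro sulfone (2,2-dioxide of 17 bearing Cl on one S–CH2 carbon), via α-chloro sulfide 18 (not isolated)
Conditions: N-chlorosuccinimide, CH2Cl2, 0 °C → rt; then mCPBA (2.2 equiv), NaHCO3, CH2Cl2, 0 °C
Reagents that add atoms: N-chlorosuccinimide, O=C1CCC(=O)N1Cl; 3-chloroperbenzoic acid, OOC(=O)c1cccc(Cl)c1
Why: Pummerer-type α-chlorination of the sulfide followed at once by peracid oxidation to the sulfone; either α-carbon may be chlorinated since both isomers lead to the same alkene.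

Step 13
Reactants: 19 α-chloro sulfone
Product: 20 5-({8-[(1R,3S,6S)-bicyclo[4.2.0]oct-7-en-3-yl]octyl}oxy)-2,2-dimethyl-1,3-dioxane (ring-B cyclobutene)
Conditions: KOtBu (3 equiv), THF, −78 → 0 °C
Reagents that add atoms: none
Why: Ramberg–Bäcklund reaction, in which α'-deprotonation, 1,3-displacement of chloride to the episulfone and loss of SO2 give the cis-fused cyclobutene, as known for fused 2-chlorothiolane 1,1-dioxides; the ring-A centres are not touched.

Step 14
Reactants: 20 ring-B cyclobutene; 21 cyclopent-2-enone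
Product: 22 5-{8-[(2,2-dimethyl-1,3-dioxan-5-yl)oxy]octyl}tetracyclo[6.5.0.0(2,7).0(9,13)]tridecan-10-one (rings A, B, C and a cyclopentanone fused linearly; all fusions cis, neighbouring rings anti)
Conditions: hν (medium-pressure Hg lamp, uranium-glass filter, λ > 330 nm), 21 (5 equiv, in portions), CH2Cl2, −40 °C
Reagents that add atoms: none
Why: Enone–alkene [2+2] photocycloaddition through the enone triplet, where addition to the convex face of the cyclobutene (away from ring A) and the anti placement of the five-membered ring and ring B across the new ring C should set all four new centres, a cyclopentenone being able to give only a cis ring fusion.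

Step 15
Reactants: 22 tetracyclic ketone
Product: 24 11-diazo derivative of 22 (α-diazo ketone with the diazo group on the CH2 side), via α-trifluoroacetyl ketone 23 (not isolated)
Conditions: LiN(SiMe3)2, THF, −78 °C; CF3CO2CH2CF3, −78 °C; cold aq. citric acid wash; then MsN3, Et3N, H2O (1 equiv), MeCN, rt
Reagents that add atoms: methanesulfonyl azide, CS(=O)(=O)N=[N+]=[N-]
Why: Deacylative diazo transfer (Regitz type, through the trifluoroacetyl-activated ketone), in which kinetic enolisation occurs at the CH2 group because the other α-position is the ring-fusion CH, so the diazo group can only be placed on the CH2 side.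

Step 16
Reactants: 24 α-diazo ketone
Product: 26 methyl 5-{8-[(2,2-dimethyl-1,3-dioxan-5-yl)oxy]octyl}tetracyclo[6.4.0.0(2,7).0(9,12)]dodecane-10-carboxylate (ring D formed; ester drawn cis to ring C), via ketene 25 (not isolated)
Conditions: hν (medium-pressure Hg lamp, Pyrex, λ > 300 nm), degassed MeOH/THF, 0 °C
Reagents that add atoms: methanol, CO
Why: Light expels N2 from the 2-diazo ketone and the C/D fusion carbon bonded to the carbonyl shifts to the diazo carbon (Wolff rearrangement), giving ketene 25 that methanol traps as the ester; the closest known reaction type is the photochemical Wolff ring contraction of 2-diazocyclopentanones to cyclobutanecarboxylates, which has been run on strained fused cyclobutanes. Ring D is not closed end to end: it arises by a 1,2-shift that pushes the carbonyl carbon out of the five-membered ring (ring contraction), so one new C–C bond turns the cyclopentanone into the cyclobutane. The migrating fusion carbon keeps its configuration because the shift is suprafacial with retention, and the other fusion carbon is untouched, so the cis C/D fusion and the anti relation to ring B from step 14 are carried over. The only new stereocentre, the ester carbon, is set by protonation of the ketene-derived enol on the exposed convex face (ester cis to ring C expected) and does not matter because it becomes CH2 in step 18. The step needs the rearrangement to outrun O–H insertion of a free carbene into methanol and 1,2-hydride shift from the adjacent CH2; the ring-locked s-cis geometry of the cyclic diazo ketone, which favours concerted migration, and the good migratory aptitude of the strained secondary fusion carbon should secure this. The regioisomeric diazo ketone contracts in the same way to an ester that converges on the same compound in step 18.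

Step 17
Reactants: 26 ring-D methyl ester
Product: 27 ring-D carboxylic acid (5-substituted tetracyclo[6.4.0.0(2,7).0(9,12)]dodecane-10-carboxylic acid)
Conditions: LiOH·H2O, THF/MeOH/H2O, rt → 40 °C; cold aq. citric acid to pH 4
Reagents that add atoms: lithium hydroxide, [Li+].[OH-]
Why: Ester saponification; any epimerisation at the carboxyl-bearing carbon is harmless because that centre is removed next.

Step 18
Reactants: 27 ring-D acid
Product: 29 5-{[8-(tetracyclo[6.4.0.0(2,7).0(9,12)]dodecan-4-yl)octyl]oxy}-2,2-dimethyl-1,3-dioxane (ladder acetonide), via thiohydroxamate ester 28 (not isolated)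
Conditions: N-hydroxypyridine-2-thione, DCC, DMAP (cat.), CH2Cl2, 0 °C → rt, dark; then t-BuSH (20 equiv), hν (tungsten lamp), 0–10 °C
Reagents that add atoms: none
Why: Barton reductive decarboxylation, in which the thiohydroxamate ester fragments under visible light to CO2 and a secondary cyclobutyl radical that the thiol in large excess should quench faster than the ring can open, turning the former ester carbon into CH2.

Step 19
Reactants: 29 ladder acetonide
Product: 30 2-{[8-(tetracyclo[6.4.0.0(2,7).0(9,12)]dodecan-4-yl)octyl]oxy}propane-1,3-diol (target; all fusions cis, neighbouring rings anti, chain cis to ring B)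
Conditions: AcOH/H2O/THF (4:1:1), 40 °C
Reagents that add atoms: none
Why: Mild acid hydrolysis of the isopropylidene acetal; the saturated ladder hydrocarbon and the ether are stable to aqueous acetic acid.

**Compound list**

1 | cyclohexa-1,3-diene | C1=CC=CCC1 | starting material
2 | 3-acryloyl-1,3-oxazolidin-2-one | C=CC(=O)N1CCOC1=O | starting material
3 | 3-[(1S,2S,4S)-bicyclo[2.2.2]oct-5-ene-2-carbonyl]-1,3-oxazolidin-2-one | C1=C[C@H]2CC[C@@H]1[C@H](C2)C(=O)N1CCOC1=O | intermediate
4 | (1S,2S,4S)-bicyclo[2.2.2]oct-5-ene-2-carboxylic acid | C1=C[C@H]2CC[C@@H]1[C@H](C2)C(=O)O | intermediate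
5 | (1S,2R,5S)-2,5-bis(hydroxymethyl)cyclohexane-1-carboxylic acid (all-cis; not isolated) | OC[C@H]1CC[C@@H](CO)[C@H](C1)C(=O)O | intermediate
6 | (3aR,6S,7aS)-6-(hydroxymethyl)hexahydro-2-benzofuran-1(3H)-one | OC[C@H]1CC[C@@H]2[C@H](C1)C(=O)OC2 | intermediate
7 | (3aR,6S,7aS)-1-oxooctahydro-2-benzofuran-6-carbaldehyde | O=C[C@H]1CC[C@@H]2[C@H](C1)C(=O)OC2 | intermediate
8 | 1,7-dibromoheptane | BrCCCCCCCBr | starting material
9 | 2,2-dimethyl-1,3-dioxan-5-ol | CC1(C)OCC(O)CO1 | starting material
10 | 5-[(7-bromoheptyl)oxy]-2,2-dimethyl-1,3-dioxane | CC1(C)OCC(CO1)OCCCCCCCBr | intermediate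
11 | {7-[(2,2-dimethyl-1,3-dioxan-5-yl)oxy]heptyl}triphenylphosphonium bromide | CC1(C)OCC(CO1)OCCCCCCC[P+](c1ccccc1)(c1ccccc1)c1ccccc1.[Br-] | intermediate
12 | {7-[(2,2-dimethyl-1,3-dioxan-5-yl)oxy]heptylidene}triphenylphosphorane (not isolated) | CC1(C)OCC(CO1)OCCCCCCC=P(c1ccccc1)(c1ccccc1)c1ccccc1 | intermediate
13 | (3aR,6S,7aS)-6-{(1Z)-8-[(2,2-dimethyl-1,3-dioxan-5-yl)oxy]oct-1-en-1-yl}hexahydro-2-benzofuran-1(3H)-one | CC1(C)OCC(CO1)OCCCCCC/C=C\[C@H]1CC[C@@H]2[C@H](C1)C(=O)OC2 | intermediate
14 | (3aR,6S,7aS)-6-{8-[(2,2-dimethyl-1,3-dioxan-5-yl)oxy]octyl}hexahydro-2-benzofuran-1(3H)-one | CC1(C)OCC(CO1)OCCCCCCCC[C@H]1CC[C@@H]2[C@H](C1)C(=O)OC2 | intermediate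
15 | [(1R,2S,4S)-4-{8-[(2,2-dimethyl-1,3-dioxan-5-yl)oxy]octyl}cyclohexane-1,2-diyl]dimethanol | CC1(C)OCC(CO1)OCCCCCCCC[C@H]1CC[C@@H](CO)[C@H](C1)CO | intermediate
16 | bis(methanesulfonate) of 15 | CC1(C)OCC(CO1)OCCCCCCCC[C@H]1CC[C@@H](COS(C)(=O)=O)[C@H](C1)COS(C)(=O)=O | intermediate
17 | (3aS,5S,7aR)-5-{8-[(2,2-dimethyl-1,3-dioxan-5-yl)oxy]octyl}octahydro-2-benzothiophene | CC1(C)OCC(CO1)OCCCCCCCC[C@H]1CC[C@@H]2[C@H](C1)CSC2 | intermediate
18 | α-chloro sulfide of 17 (Cl on one S–CH2 carbon, isomer mixture; not isolated) | CC1(C)OCC(CO1)OCCCCCCCC[C@H]1CC[C@@H]2[C@H](C1)C(Cl)SC2 | intermediate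
19 | α-chloro sulfone (2,2-dioxide of 18, isomer mixture) | CC1(C)OCC(CO1)OCCCCCCCC[C@H]1CC[C@@H]2[C@H](C1)C(Cl)S(=O)(=O)C2 | intermediate
20 | 5-({8-[(1R,3S,6S)-bicyclo[4.2.0]oct-7-en-3-yl]octyl}oxy)-2,2-dimethyl-1,3-dioxane | CC1(C)OCC(CO1)OCCCCCCCC[C@H]1CC[C@@H]2[C@H](C1)C=C2 | intermediate
21 | cyclopent-2-enone | O=C1C=CCC1 | starting material
22 | 5-{8-[(2,2-dimethyl-1,3-dioxan-5-yl)oxy]octyl}tetracyclo[6.5.0.0(2,7).0(9,13)]tridecan-10-one, cis,anti,cis,anti,cis | CC1(C)OCC(CO1)OCCCCCCCC[C@H]1CC[C@@H]2[C@H](C1)[C@H]1[C@@H]3C(=O)CC[C@@H]3[C@@H]21 | intermediate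
23 | 11-(trifluoroacetyl) derivative of 22 (not isolated) | CC1(C)OCC(CO1)OCCCCCCCC[C@H]1CC[C@@H]2[C@H](C1)[C@H]1[C@@H]3C(=O)C(C(=O)C(F)(F)F)C[C@@H]3[C@@H]21 | intermediate
24 | 11-diazo derivative of 22 (α-diazo ketone) | CC1(C)OCC(CO1)OCCCCCCCC[C@H]1CC[C@@H]2[C@H](C1)[C@H]1[C@@H]3C(=O)C(=[N+]=[N-])C[C@@H]3[C@@H]21 | intermediate
25 | ring-D ketene (not isolated) | CC1(C)OCC(CO1)OCCCCCCCC[C@H]1CC[C@@H]2[C@H](C1)[C@H]1[C@@H]3C(=C=O)C[C@@H]3[C@@H]21 | intermediate
26 | methyl 5-{8-[(2,2-dimethyl-1,3-dioxan-5-yl)oxy]octyl}tetracyclo[6.4.0.0(2,7).0(9,12)]dodecane-10-carboxylate (ester cis to ring C drawn; epimer equally usable) | CC1(C)OCC(CO1)OCCCCCCCC[C@H]1CC[C@@H]2[C@H](C1)[C@H]1[C@@H]3[C@H](C(=O)OC)C[C@@H]3[C@@H]21 | intermediate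
27 | corresponding ring-D carboxylic acid | CC1(C)OCC(CO1)OCCCCCCCC[C@H]1CC[C@@H]2[C@H](C1)[C@H]1[C@@H]3[C@H](C(=O)O)C[C@@H]3[C@@H]21 | intermediate
28 | 2-thioxopyridin-1(2H)-yl ester of 27 (not isolated) | CC1(C)OCC(CO1)OCCCCCCCC[C@H]1CC[C@@H]2[C@H](C1)[C@H]1[C@@H]3[C@H](C(=O)ON4C=CC=CC4=S)C[C@@H]3[C@@H]21 | intermediate
29 | 5-{[8-(tetracyclo[6.4.0.0(2,7).0(9,12)]dodecan-4-yl)octyl]oxy}-2,2-dimethyl-1,3-dioxane | CC1(C)OCC(CO1)OCCCCCCCC[C@H]1CC[C@@H]2[C@H](C1)[C@H]1[C@@H]3CC[C@@H]3[C@@H]21 | intermediate
30 | 2-{[8-(tetracyclo[6.4.0.0(2,7).0(9,12)]dodecan-4-yl)octyl]oxy}propane-1,3-diol (CNP0193334.1) | OCC(CO)OCCCCCCCC[C@H]1CC[C@@H]2[C@H](C1)[C@H]1[C@@H]3CC[C@@H]3[C@@H]21 | target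

**Count and risks**

Total steps: 19. Longest linear sequence: 17 (steps 1–4 and 7–19); steps 5–6 make the chain fragment.

Risk 1, step 14 (crossed photocycloaddition). Photodimerisation of the enone and light-induced α-cleavage of the product ketone may use up material faster than the crossed addition to the limiting cyclobutene, and the anti selectivity across ring C may erode. The fallback sets out from 20 and comes back at 26. Acetophenone-sensitised [2+2] photocycloaddition of maleic anhydride in excess, which leaves no photolabile ketone, should give the ring-C anhydride F1. LiAlH4 reduces it to the cis-bis(hydroxymethyl) compound F2, and I2, PPh3 and imidazole convert this into the cis-bis(iodomethyl) compound F3. 2-Lithio-1,3-dithiane followed by a second equivalent of n-BuLi closes the spiro-dithiane F4 (Corey–Seebach double alkylation). MeI and CaCO3 in aqueous MeCN free the symmetrical five-ring ketone F5, whose carbonyl lies between two CH2 groups. Deacylative diazo transfer as in step 15, through the α-trifluoroacetyl ketone F6, gives the isomeric α-diazo ketone F7. Its photolysis in MeOH passes through the same ketene 25 and gives 26, so the Wolff contraction is kept and only the way to the five-membered ketone changes.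

Risk 2, step 13 (with the chlorination of step 12). Loss of HCl toward the ring-fusion hydrogen, either from the α-chloro sulfide before oxidation or from the chloro sulfone as a vinyl sulfone, may outrun episulfone formation and SO2 extrusion. The fallback sets out from 15 and comes back at 20. Swern oxidation gives the cis-dialdehyde F8, used cold and at once. Pinacol cyclisation with SmI2 (divalent samarium) in THF/t-BuOH gives the cis-cyclobutane-1,2-diol F9. 1,1'-Thiocarbonyldiimidazole gives the cyclic thionocarbonate F10, and Corey–Winter fragmentation with 1,3-dimethyl-2-phenyl-1,3,2-diazaphospholidine at 40 °C gives 20.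

Risk 3, step 18 (radical decarboxylation). β-Scission of the cyclobutyl radical next to ring C, which would open the ladder, may compete with hydrogen transfer from the thiol. The fallback sets out from 26 and comes back at 29. DIBAL-H in CH2Cl2 at −78 °C gives the ring-D carbaldehyde F11, and stoichiometric RhCl(PPh3)3 in toluene at reflux removes CO (Tsuji–Wilkinson decarbonylation, a two-electron path without a free radical).

**Further compounds**

F1 | step 14 | ring-C anhydride (maleic anhydride photoadduct of 20, anti to ring B) | CC1(C)OCC(CO1)OCCCCCCCC[C@H]1CC[C@@H]2[C@H](C1)[C@H]1[C@@H]3C(=O)OC(=O)[C@@H]3[C@@H]21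
F2 | step 14 | cis-bis(hydroxymethyl) compound on ring C | CC1(C)OCC(CO1)OCCCCCCCC[C@H]1CC[C@@H]2[C@H](C1)[C@H]1[C@H](CO)[C@H](CO)[C@@H]21
F3 | step 14 | cis-bis(iodomethyl) compound on ring C | CC1(C)OCC(CO1)OCCCCCCCC[C@H]1CC[C@@H]2[C@H](C1)[C@H]1[C@H](CI)[C@H](CI)[C@@H]21
F4 | step 14 | spiro-1,3-dithiane of the symmetrical five-ring ketone | CC1(C)OCC(CO1)OCCCCCCCC[C@H]1CC[C@@H]2[C@H](C1)[C@H]1[C@@H]3CC4(SCCCS4)C[C@@H]3[C@@H]21
F5 | step 14 | symmetrical five-ring ketone (tetracyclo[6.5.0.0(2,7).0(9,13)]tridecan-11-one core) | CC1(C)OCC(CO1)OCCCCCCCC[C@H]1CC[C@@H]2[C@H](C1)[C@H]1[C@@H]3CC(=O)C[C@@H]3[C@@H]21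
F6 | step 14 | α-trifluoroacetyl ketone from F5 (not isolated) | CC1(C)OCC(CO1)OCCCCCCCC[C@H]1CC[C@@H]2[C@H](C1)[C@H]1[C@@H]3C(C(=O)C(F)(F)F)C(=O)C[C@@H]3[C@@H]21
F7 | step 14 | isomeric α-diazo ketone (10-diazo-11-one) | CC1(C)OCC(CO1)OCCCCCCCC[C@H]1CC[C@@H]2[C@H](C1)[C@H]1[C@@H]3C(=[N+]=[N-])C(=O)C[C@@H]3[C@@H]21
F8 | step 13 | cis-cyclohexane-1,2-dicarbaldehyde bearing the chain | CC1(C)OCC(CO1)OCCCCCCCC[C@H]1CC[C@@H](C=O)[C@H](C1)C=O
F9 | step 13 | cis-cyclobutane-1,2-diol (3-substituted bicyclo[4.2.0]octane-7,8-diol) | CC1(C)OCC(CO1)OCCCCCCCC[C@H]1CC[C@@H]2[C@H](C1)C(O)C2O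
F10 | step 13 | cyclic thionocarbonate of F9 | CC1(C)OCC(CO1)OCCCCCCCC[C@H]1CC[C@@H]2[C@H](C1)C1OC(=S)OC21
F11 | step 18 | ring-D carbaldehyde | CC1(C)OCC(CO1)OCCCCCCCC[C@H]1CC[C@@H]2[C@H](C1)[C@H]1[C@@H]3[C@H](C=O)C[C@@H]3[C@@H]21
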